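**Plan**

1. Locants (clerodane-type, used in all names): C2 ketone, C1 its CH2, bridgeheads C3 and C10, C4 (CHMe, C18), C5 (CMe, C19), C6 (CHOAc), C7, C8 (CHMe, C17), C9 (quaternary), C20 (bridging CH2), C11–C16 side chain with C13 the carbinol.
2. The bicyclo[2.2.2]octan-2-one (bridges C1–C2, C4–C5, C9–C20) has its ketone on one two-carbon bridge and the C6 oxygen next to C5. This is the retron of a 2-silyloxycyclohexa-1,3-diene adding to an enone, so C3–C4 and C5–C10 are cut. That opens the carbocycle C3–C4–C5–C10–C9–C20, and with it ring B (C5–C10), down to monocyclic trienone 30.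
3. Further cuts: C5–C6 (Weinreb amide plus butenyllithium), the C2 oxygen (allylic oxidation), C8–C9 (Ireland–Claisen of propanoate 16), C9–C11 (Grignard of bromide 10 plus 3-ethoxycyclohexenone).
4. Forward order: side chain (steps 1–6), cyclohexene with quaternary C9 (7–10), tether and diene (11–15), all three remaining rings in one cycloaddition (16), end game (17–19).
5. Stereochemistry: C13 from Sharpless epoxidation and reductive epoxide opening; the C1 carbinol from CBS reduction, relayed to C9 and C8 by the chair Claisen; C3, C4, C5, C10 from the tether-controlled cycloaddition of the (E)-enone; C6 from thermodynamic (dissolving-metal) reduction.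

Key step: step 16

Remark: compounds 1, 11 and 27 are taken as commercial; descriptors in the names refer to the locants above or to the local name.

**Step 1**
Reactants: 1 tert-butyl(but-3-yn-1-yloxy)dimethylsilane
Product: 4 (E)-5-(tert-butyldimethylsilyloxy)-3-methylpent-2-en-1-ol, via alkenylalane 2 (not isolated), via lithium aluminate 3 (not isolated)
Conditions: AlMe3, Cp2ZrCl2 (cat.), CH2Cl2, 0 °C to rt; then n-BuLi, THF/hexane, −78 °C; (CH2O)n, −78 °C to rt; aq. Rochelle salt
Reagents that add atoms: trimethylaluminium, C[Al](C)C; formaldehyde (as paraformaldehyde), C=O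
Why: Negishi zirconium-catalysed syn-carboalumination puts Me and Al cis across the terminal alkyne, and hydroxymethylation of the derived aluminate with retention should give only the (E)-trisubstituted allylic alcohol.

**Step 2**
Reactants: 4 (E)-5-(tert-butyldimethylsilyloxy)-3-methylpent-2-en-1-ol
Product: 5 [(2S,3S)-3-[2-(tert-butyldimethylsilyloxy)ethyl]-3-methyloxiran-2-yl]methanol
Conditions: Ti(OiPr)4 (cat.), L-(+)-diethyl tartrate (cat.), t-BuOOH, 4 Å sieves, CH2Cl2, −20 °C
Reagents that add atoms: tert-butyl hydroperoxide, CC(C)(C)OO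
Why: Sharpless asymmetric epoxidation of an (E)-trisubstituted allylic alcohol with the L-(+)-tartrate should deliver oxygen to the face that gives the (2S,3S)-epoxide, which fixes the later C13 centre.

**Step 3**
Reactants: 5 [(2S,3S)-3-[2-(tert-butyldimethylsilyloxy)ethyl]-3-methyloxiran-2-yl]methanol
Product: 7 (3S)-5-(tert-butyldimethylsilyloxy)-3-methylpent-1-en-3-ol, via epoxy iodide 6 (not isolated)
Conditions: I2, PPh3, imidazole, THF, 0 °C; filter; then Zn dust, AcOH, EtOH, 0 °C to rt
Reagents that add atoms: none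
Why: Appel iodination followed by zinc-induced reductive β-elimination of the 2,3-epoxy iodide breaks only the secondary C–O bond, so the tertiary C–O bond keeps its configuration and the vinyl group appears (epoxy alcohol to allylic alcohol transposition).

**Step 4**
Reactants: 7 (3S)-5-(tert-butyldimethylsilyloxy)-3-methylpent-1-en-3-ol
Product: 8 (3S)-3-methylpent-4-ene-1,3-diol
Conditions: Bu4NF, THF, 0 °C to rt
Reagents that add atoms: none
Why: Fluoride cleaves the primary silyl ether and leaves the tertiary allylic alcohol untouched.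

**Step 5**
Reactants: 8 (3S)-3-methylpent-4-ene-1,3-diol
Product: 9 (3S)-5-bromo-3-methylpent-1-en-3-ol
Conditions: CBr4, PPh3, CH2Cl2, 0 °C
Reagents that add atoms: tetrabromomethane, BrC(Br)(Br)Br
Why: Appel bromination should be selective for the primary alcohol, because the tertiary alcohol does not form an oxyphosphonium ion at 0 °C.

**Step 6**
Reactants: 9 (3S)-5-bromo-3-methylpent-1-en-3-ol
Product: 10 {[(3S)-5-bromo-3-methylpent-1-en-3-yl]oxy}triethylsilane
Conditions: Et3SiOTf, 2,6-lutidine, CH2Cl2, −78 to 0 °C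
Reagents that add atoms: triethylsilyl triflate, CC[Si](CC)(CC)OS(=O)(=O)C(F)(F)F
Why: Silyl triflate silylation of the tertiary alcohol gives an ether that should survive the organometallic, base and oxidation steps and is removed by fluoride at the end.

**Step 7**
Reactants: 10 {[(3S)-5-bromo-3-methylpent-1-en-3-yl]oxy}triethylsilane; 11 3-ethoxycyclohex-2-en-1-one
Product: 14 3-[(3S)-3-methyl-3-(triethylsilyloxy)pent-4-en-1-yl]cyclohex-2-en-1-one, via Grignard reagent 12 (not isolated), via magnesium alkoxide 13 (not isolated)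
Conditions: Mg turnings, THF, rt; add 11, 0 °C; then 1 M HCl, THF, 0 °C, short
Reagents that add atoms: water, O
Why: Stork–Danheiser sequence, in which 1,2-addition of the Grignard reagent to the vinylogous ester and acid hydrolysis with allylic transposition should give the 3-alkyl enone.

**Step 8**
Reactants: 14 3-[(3S)-3-methyl-3-(triethylsilyloxy)pent-4-en-1-yl]cyclohex-2-en-1-one
Product: 15 (1S)-3-[(3S)-3-methyl-3-(triethylsilyloxy)pent-4-en-1-yl]cyclohex-2-en-1-ol
Conditions: (R)-2-methyl-CBS-oxazaborolidine (0.2 equiv), catecholborane, toluene, −78 °C; aq. NaOH work-up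
Reagents that add atoms: none
Why: Corey–Bakshi–Shibata reduction with the alkene flank as the large group should give the (S)-allylic alcohol under reagent control, and catecholborane at −78 °C leaves the vinyl group unhydroborated.

**Step 9**
Reactants: 15 (1S)-3-[(3S)-3-methyl-3-(triethylsilyloxy)pent-4-en-1-yl]cyclohex-2-en-1-ol
Product: 16 (1S)-3-[(3S)-3-methyl-3-(triethylsilyloxy)pent-4-en-1-yl]cyclohex-2-en-1-yl propanoate
Conditions: (EtCO)2O, Et3N, DMAP (cat.), CH2Cl2, 0 °C to rt
Reagents that add atoms: propanoic anhydride, CCC(=O)OC(=O)CC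
Why: DMAP-catalysed acylation of the secondary allylic alcohol with retention at the carbinol.

**Step 10**
Reactants: 16 (1S)-3-[(3S)-3-methyl-3-(triethylsilyloxy)pent-4-en-1-yl]cyclohex-2-en-1-yl propanoate
Product: 20 (2S)-2-[(1S)-1-[(3S)-3-methyl-3-(triethylsilyloxy)pent-4-en-1-yl]cyclohex-2-en-1-yl]propanoic acid, via lithium enolate 17 (not isolated), via silyl ketene acetal 18 (not isolated), via trimethylsilyl ester 19 (not isolated)
Conditions: LDA, THF, −78 °C; Me3SiCl/Et3N, −78 °C to rt, then 60 °C; brief 1 M HCl work-up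
Reagents that add atoms: none
Why: Ireland–Claisen rearrangement, in which LDA in THF gives the (E)-silyl ketene acetal and the chair [3,3] shift (methyl turned away from ring CH2 C20) delivers C8 to C9 on the face of the departing C1–O bond, so the carbinol configuration should be relayed to quaternary C9 and to the C8 methyl centre.

**Step 11**
Reactants: 20 (2S)-2-[(1S)-1-[(3S)-3-methyl-3-(triethylsilyloxy)pent-4-en-1-yl]cyclohex-2-en-1-yl]propanoic acid
Product: 22 (3S)-1-diazo-3-[(1S)-1-[(3S)-3-methyl-3-(triethylsilyloxy)pent-4-en-1-yl]cyclohex-2-en-1-yl]butan-2-one, via acid chloride 21 (not isolated)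
Conditions: 1-chloro-N,N,2-trimethylprop-1-en-1-amine, CH2Cl2, 0 °C; then CH2N2 (excess), Et2O, 0 °C
Reagents that add atoms: diazomethane, C=[N+]=[N-]
Why: First half of an Arndt–Eistert homologation, with neutral acid chloride formation and acylation of diazomethane in the absence of amine base, so C8 should not epimerise through a ketene.

**Step 12**
Reactants: 22 (3S)-1-diazo-3-[(1S)-1-[(3S)-3-methyl-3-(triethylsilyloxy)pent-4-en-1-yl]cyclohex-2-en-1-yl]butan-2-one
Product: 24 (3R)-N-methoxy-N-methyl-3-[(1R)-1-[(3S)-3-methyl-3-(triethylsilyloxy)pent-4-en-1-yl]cyclohex-2-en-1-yl]butanamide, via ketene 23 (not isolated)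
Conditions: PhCO2Ag (cat.), Et3N, MeNH(OMe), THF, −20 °C to rt, dark
Reagents that add atoms: N,O-dimethylhydroxylamine, CNOC
Why: Silver-catalysed Wolff rearrangement with retention at the migrating C8, the ketene being trapped by the hydroxylamine to give the homologated Weinreb amide directly (the descriptors change only through CIP priorities).

**Step 13**
Reactants: 24 (3R)-N-methoxy-N-methyl-3-[(1R)-1-[(3S)-3-methyl-3-(triethylsilyloxy)pent-4-en-1-yl]cyclohex-2-en-1-yl]butanamide
Product: 25 (3R)-N-methoxy-N-methyl-3-[(1S)-1-[(3S)-3-methyl-3-(triethylsilyloxy)pent-4-en-1-yl]-4-oxocyclohex-2-en-1-yl]butanamide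
Conditions: Rh2(cap)4 (dirhodium tetracaprolactamate, cat.), t-BuOOH, K2CO3, CH2Cl2, rt
Reagents that add atoms: tert-butyl hydroperoxide, CC(C)(C)OO
Why: Dirhodium-catalysed allylic C–H oxidation, where C2 is the only allylic CH2 in the molecule (C9 is quaternary and the side-chain vinyl has no allylic hydrogen), so only the C2 enone should form.

**Step 14**
Reactants: 25 (3R)-N-methoxy-N-methyl-3-[(1S)-1-[(3S)-3-methyl-3-(triethylsilyloxy)pent-4-en-1-yl]-4-oxocyclohex-2-en-1-yl]butanamide
Product: 26 (3R)-3-[(1S)-4-(tert-butyldimethylsilyloxy)-1-[(3S)-3-methyl-3-(triethylsilyloxy)pent-4-en-1-yl]cyclohexa-2,4-dien-1-yl]-N-methoxy-N-methylbutanamide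
Conditions: t-BuMe2SiOTf, Et3N, CH2Cl2, −78 to 0 °C
Reagents that add atoms: tert-butyldimethylsilyl triflate, CC(C)(C)[Si](C)(C)OS(=O)(=O)C(F)(F)F
Why: Soft enolisation can only remove a C3 hydrogen because C9 is quaternary, giving the cross-conjugated 2-silyloxy diene, which also masks the ring ketone against the organolithium of the next step.

**Step 15**
Reactants: 26 (3R)-3-[(1S)-4-(tert-butyldimethylsilyloxy)-1-[(3S)-3-methyl-3-(triethylsilyloxy)pent-4-en-1-yl]cyclohexa-2,4-dien-1-yl]-N-methoxy-N-methylbutanamide; 27 (E)-2-bromobut-2-ene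
Product: 30 (2E,6R)-6-[(1S)-4-(tert-butyldimethylsilyloxy)-1-[(3S)-3-methyl-3-(triethylsilyloxy)pent-4-en-1-yl]cyclohexa-2,4-dien-1-yl]-3-methylhept-2-en-4-one, via butenyllithium 28 (not isolated), via lithium hemiaminal 29 (not isolated)
Conditions: 27, t-BuLi (2 equiv), Et2O, −78 °C; add 26, THF, −78 °C; sat. NH4Cl, −78 to 0 °C; crude 30 kept cold
Reagents that add atoms: none
Why: Weinreb ketone synthesis, in which bromine–lithium exchange keeps the alkene geometry and the chelated adduct releases the (E)-enone only on quench, so over-addition should not occur.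

**Step 16**
Reactants: 30 (2E,6R)-6-[(1S)-4-(tert-butyldimethylsilyloxy)-1-[(3S)-3-methyl-3-(triethylsilyloxy)pent-4-en-1-yl]cyclohexa-2,4-dien-1-yl]-3-methylhept-2-en-4-one
Product: 31 tricyclic silyl enol ether: 2-(tert-butyldimethylsilyloxy)-6-oxo tricycle with C1=C2 enol ether and 13-O-triethylsilyl group, (3R,4R,5S,8R,9S,10S,13S)
Conditions: toluene (0.01 M), BHT (cat.), Et3N (trace), 90–110 °C, sealed tube
Reagents that add atoms: none
Why: Thermal intramolecular Diels–Alder reaction in which the electron-rich 2-silyloxy diene C3=C2(OSi)–C1=C10 (largest HOMO coefficient at C3) adds suprafacially to the enone C4=C5–C6=O, C3 bonding to the β-carbon C4 and C10 to the α-carbon C5. The closest known reaction types are intramolecular Diels–Alder reactions of cyclohexa-1,3-dienes tethered at the sp3 carbon next to the diene, and the intramolecular double Michael reaction of cyclohexenone dienolates with tethered acceptors. Ring B (C5–C6–C7–C8–C9–C10) closes as a six-membered ring through the three-atom tether C6–C7–C8 anchored on C9, while the two new bonds C3–C4 and C5–C10 close the bicyclo[2.2.2]octene, that is the carbocycle C3–C4–C5–C10–C9–C20 together with the enol ether ring C1–C2–C3–C4–C5–C10. C3 and C10 follow from C9, because the tether reaches only the diene face that carries C8; C5 follows from the tether, which forces C6 to the side of the C9–C20 bridge and C19 toward the enol ether bridge; C4 follows from the (E)-enone geometry, which keeps C18 cis to C19. The step needs regioselectivity (C5 to C10, not to C3) and chemoselectivity (the ring ketone alone as diene, the side-chain vinyl inert), secured by the tether length, the matched polarity of diene and enone, and the one-directional enol silylation of the 4,4-disubstituted enone.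

**Step 17**
Reactants: 31 tricyclic silyl enol ether (6-ketone)
Product: 32 tricyclic silyl enol ether with equatorial 6-hydroxyl, (3R,4R,5S,6R,8R,9S,10S,13S)
Conditions: Li, NH3(l), THF, t-BuOH, −78 °C; NH4Cl
Reagents that add atoms: none
Why: Dissolving-metal reduction should give the thermodynamically preferred equatorial C6 alcohol (the axial epimer would be 1,3-diaxial to the C8 methyl), while C2 stays masked as its silyl enol ether and the isolated vinyl group is inert.

**Step 18**
Reactants: 32 tricyclic silyl enol ether with equatorial 6-hydroxyl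
Product: 33 6-acetate of 32, (3R,4R,5S,6R,8R,9S,10S,13S)
Conditions: Ac2O, pyridine, DMAP (cat.), CH2Cl2, rt
Reagents that add atoms: acetic anhydride, CC(=O)OC(C)=O
Why: DMAP-catalysed acetylation of the secondary alcohol, under which the silyl enol ether and the tertiary silyl ether should not react.

**Step 19**
Reactants: 33 6-acetate of 32
Product: 34 CNP0281208.1, (3R,4R,5S,6R,8R,9S,10S,13S)-6-acetoxy-13-hydroxy-3,20-cycloclerod-14-en-2-one
Conditions: HF·pyridine, pyridine, THF, 0 °C to rt
Reagents that add atoms: none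
Why: Buffered HF should cleave the silyl enol ether (protonation at C1 gives the C2 ketone) and the tertiary triethylsilyl ether in one operation without touching the acetate.

**Compound list**

1 | tert-butyl(but-3-yn-1-yloxy)dimethylsilane | C#CCCO[Si](C)(C)C(C)(C)C | starting material
2 | (E)-[4-(tert-butyldimethylsilyloxy)-2-methylbut-1-en-1-yl]dimethylalane (Al cis to the C2 methyl) | C[Al](C)/C=C(\C)CCO[Si](C)(C)C(C)(C)C | intermediate
3 | lithium butyl[(E)-4-(tert-butyldimethylsilyloxy)-2-methylbut-1-en-1-yl]dimethylaluminate | [Li+].CCCC[Al-](C)(C)/C=C(\C)CCO[Si](C)(C)C(C)(C)C | intermediate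
4 | (E)-5-(tert-butyldimethylsilyloxy)-3-methylpent-2-en-1-ol | OC/C=C(\C)CCO[Si](C)(C)C(C)(C)C | intermediate
5 | [(2S,3S)-3-[2-(tert-butyldimethylsilyloxy)ethyl]-3-methyloxiran-2-yl]methanol | OC[C@@H]1O[C@@]1(C)CCO[Si](C)(C)C(C)(C)C | intermediate
6 | (2R,3S)-2-(iodomethyl)-3-methyl-3-[2-(tert-butyldimethylsilyloxy)ethyl]oxirane | IC[C@@H]1O[C@@]1(C)CCO[Si](C)(C)C(C)(C)C | intermediate
7 | (3S)-5-(tert-butyldimethylsilyloxy)-3-methylpent-1-en-3-ol | C=C[C@@](C)(O)CCO[Si](C)(C)C(C)(C)C | intermediate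
8 | (3S)-3-methylpent-4-ene-1,3-diol | C=C[C@@](C)(O)CCO | intermediate
9 | (3S)-5-bromo-3-methylpent-1-en-3-ol | C=C[C@@](C)(O)CCBr | intermediate
10 | {[(3S)-5-bromo-3-methylpent-1-en-3-yl]oxy}triethylsilane | C=C[C@@](C)(O[Si](CC)(CC)CC)CCBr | intermediate
11 | 3-ethoxycyclohex-2-en-1-one | CCOC1=CC(=O)CCC1 | starting material
12 | [(3S)-3-methyl-3-(triethylsilyloxy)pent-4-en-1-yl]magnesium bromide | C=C[C@@](C)(O[Si](CC)(CC)CC)CC[Mg]Br | intermediate
13 | bromomagnesium 3-ethoxy-1-[(3S)-3-methyl-3-(triethylsilyloxy)pent-4-en-1-yl]cyclohex-2-en-1-olate (either configuration at ring C1) | C=C[C@@](C)(O[Si](CC)(CC)CC)CCC1(O[Mg]Br)C=C(OCC)CCC1 | intermediate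
14 | 3-[(3S)-3-methyl-3-(triethylsilyloxy)pent-4-en-1-yl]cyclohex-2-en-1-one | C=C[C@@](C)(O[Si](CC)(CC)CC)CCC1=CC(=O)CCC1 | intermediate
15 | (1S)-3-[(3S)-3-methyl-3-(triethylsilyloxy)pent-4-en-1-yl]cyclohex-2-en-1-ol | C=C[C@@](C)(O[Si](CC)(CC)CC)CCC1=C[C@@H](O)CCC1 | intermediate
16 | (1S)-3-[(3S)-3-methyl-3-(triethylsilyloxy)pent-4-en-1-yl]cyclohex-2-en-1-yl propanoate | C=C[C@@](C)(O[Si](CC)(CC)CC)CCC1=C[C@@H](OC(=O)CC)CCC1 | intermediate
17 | lithium (E)-enolate of 16 (methyl cis to the ring oxygen) | C=C[C@@](C)(O[Si](CC)(CC)CC)CCC1=C[C@@H](O/C(O[Li])=C\C)CCC1 | intermediate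
18 | (E)-trimethylsilyl ketene acetal of 16 (methyl cis to the ring oxygen) | C=C[C@@](C)(O[Si](CC)(CC)CC)CCC1=C[C@@H](O/C(O[Si](C)(C)C)=C\C)CCC1 | intermediate
19 | trimethylsilyl (2S)-2-[(1S)-1-[(3S)-3-methyl-3-(triethylsilyloxy)pent-4-en-1-yl]cyclohex-2-en-1-yl]propanoate | C=C[C@@](C)(O[Si](CC)(CC)CC)CC[C@@]1(C=CCCC1)[C@H](C)C(=O)O[Si](C)(C)C | intermediate
20 | (2S)-2-[(1S)-1-[(3S)-3-methyl-3-(triethylsilyloxy)pent-4-en-1-yl]cyclohex-2-en-1-yl]propanoic acid | C=C[C@@](C)(O[Si](CC)(CC)CC)CC[C@@]1(C=CCCC1)[C@H](C)C(=O)O | intermediate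
21 | acid chloride of 20 (same configuration) | C=C[C@@](C)(O[Si](CC)(CC)CC)CC[C@@]1(C=CCCC1)[C@H](C)C(=O)Cl | intermediate
22 | (3S)-1-diazo-3-[(1S)-1-[(3S)-3-methyl-3-(triethylsilyloxy)pent-4-en-1-yl]cyclohex-2-en-1-yl]butan-2-one | C=C[C@@](C)(O[Si](CC)(CC)CC)CC[C@@]1(C=CCCC1)[C@H](C)C(=O)C=[N+]=[N-] | intermediate
23 | ketene from 22: 3-[1-(side chain)cyclohex-2-en-1-yl]but-1-en-1-one, C8 and C9 as in 24 | C=C[C@@](C)(O[Si](CC)(CC)CC)CC[C@@]1(C=CCCC1)[C@H](C)C=C=O | intermediate
24 | (3R)-N-methoxy-N-methyl-3-[(1R)-1-[(3S)-3-methyl-3-(triethylsilyloxy)pent-4-en-1-yl]cyclohex-2-en-1-yl]butanamide | C=C[C@@](C)(O[Si](CC)(CC)CC)CC[C@@]1(C=CCCC1)[C@H](C)CC(=O)N(C)OC | intermediate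
25 | (3R)-N-methoxy-N-methyl-3-[(1S)-1-[(3S)-3-methyl-3-(triethylsilyloxy)pent-4-en-1-yl]-4-oxocyclohex-2-en-1-yl]butanamide | C=C[C@@](C)(O[Si](CC)(CC)CC)CC[C@@]1(C=CC(=O)CC1)[C@H](C)CC(=O)N(C)OC | intermediate
26 | (3R)-3-[(1S)-4-(tert-butyldimethylsilyloxy)-1-[(3S)-3-methyl-3-(triethylsilyloxy)pent-4-en-1-yl]cyclohexa-2,4-dien-1-yl]-N-methoxy-N-methylbutanamide | C=C[C@@](C)(O[Si](CC)(CC)CC)CC[C@@]1(C=CC(O[Si](C)(C)C(C)(C)C)=CC1)[C@H](C)CC(=O)N(C)OC | intermediate
27 | (E)-2-bromobut-2-ene | C/C=C(\C)Br | starting material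
28 | but-2-en-2-yllithium with the two methyl groups cis (geometry kept from 27) | C/C=C(\C)[Li] | intermediate
29 | lithium hemiaminal adduct of 28 and 26 (either configuration at the new carbinol carbon) | C=C[C@@](C)(O[Si](CC)(CC)CC)CC[C@@]1(C=CC(O[Si](C)(C)C(C)(C)C)=CC1)[C@H](C)CC(O[Li])(N(C)OC)/C(C)=C/C | intermediate
30 | (2E,6R)-6-[(1S)-4-(tert-butyldimethylsilyloxy)-1-[(3S)-3-methyl-3-(triethylsilyloxy)pent-4-en-1-yl]cyclohexa-2,4-dien-1-yl]-3-methylhept-2-en-4-one | C=C[C@@](C)(O[Si](CC)(CC)CC)CC[C@@]1(C=CC(O[Si](C)(C)C(C)(C)C)=CC1)[C@H](C)CC(=O)/C(C)=C/C | intermediate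
31 | tricyclic 2-(tert-butyldimethylsilyloxy)-1-ene 6-ketone, 13-O-triethylsilyl, (3R,4R,5S,8R,9S,10S,13S) | C=C[C@@](C)(O[Si](CC)(CC)CC)CC[C@@]12C[C@H]3C(O[Si](C)(C)C(C)(C)C)=C[C@@H]1[C@](C)([C@@H]3C)C(=O)C[C@H]2C | intermediate
32 | tricyclic 2-(tert-butyldimethylsilyloxy)-1-ene 6-ol (equatorial), 13-O-triethylsilyl, (3R,4R,5S,6R,8R,9S,10S,13S) | C=C[C@@](C)(O[Si](CC)(CC)CC)CC[C@@]12C[C@H]3C(O[Si](C)(C)C(C)(C)C)=C[C@@H]1[C@](C)([C@@H]3C)[C@H](O)C[C@H]2C | intermediate
33 | 6-acetate of 32, (3R,4R,5S,6R,8R,9S,10S,13S) | C=C[C@@](C)(O[Si](CC)(CC)CC)CC[C@@]12C[C@H]3C(O[Si](C)(C)C(C)(C)C)=C[C@@H]1[C@](C)([C@@H]3C)[C@H](OC(C)=O)C[C@H]2C | intermediate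
34 | CNP0281208.1, (3R,4R,5S,6R,8R,9S,10S,13S)-6-acetoxy-13-hydroxy-3,20-cycloclerod-14-en-2-one | C=C[C@@](C)(O)CC[C@@]12C[C@H]3C(=O)C[C@@H]1[C@](C)([C@@H]3C)[C@H](OC(C)=O)C[C@H]2C | target

**Totals**

Total step count: 19. Longest linear sequence: 19 steps (1 to 34 through steps 1–19; 11 and 27 are purchased).

**Steps most likely to fail, with fallbacks**

Step 10. Diastereocontrol at C8 may be lost by leakage through the boat transition state or by incomplete (E)-enolate formation, and the shift onto the fully substituted C9 may be slow. The fallback sets out from 15 and comes back at 20; it separates the two centres. Alcohol 15 is heated with triethyl orthoacetate and catalytic propanoic acid (Johnson–Claisen, same suprafacial transfer to C9, no enolate geometry involved) to give ethyl ester F1. LiOH gives acid F2. Pivaloyl chloride/Et3N and lithiated (S)-4-benzyloxazolidin-2-one give N-acyl oxazolidinone F3. NaN(SiMe3)2 and MeI methylate the chelated (Z)-enolate on the face away from the benzyl group to give methylated imide F4. LiOH/H2O2 removes the auxiliary and returns 20.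

Step 16. The cycloaddition of the trisubstituted enone onto a diene terminus next to a quaternary carbon may be slow, with competing hydrolysis or 1,5-hydrogen shift of the silyloxy diene. The fallback sets out from 30 and comes back at 31. Bu4NF/AcOH at −20 °C removes the enol silyl group to give enedione F5. Pyrrolidine condenses with the less hindered ring enone to the cross-conjugated 2-aminodiene F6, a more nucleophilic diene that should add to the tethered enone in the same sense (Michael–Michael or [4+2]) to give tricyclic enamine F7. Aqueous acetic acid hydrolyses it to tricyclic 2,6-dione F8. t-BuMe2SiOTf (1 equiv)/Et3N at −78 °C should silylate the unhindered C2 ketone in preference to the C6 ketone, which is flanked by quaternary C5, and returns 31.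

Step 17. Stereoselectivity at C6 may be poor, or the silyl enol ether may be lost under dissolving-metal conditions. The fallback sets out from 31 and comes back at 32. LiBH(s-Bu)3 at −78 °C attacks the open face and should give the axial 6-epi alcohol F9. Meerwein–Ponndorf–Verley/Oppenauer equilibration with Al(OiPr)3 and catalytic acetone in toluene at 80 °C passes through the ketone and should settle on the equatorial alcohol 32, in which the hydroxyl is no longer 1,3-diaxial to the C8 methyl.

**Further compounds**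

F1 | step 10 | ethyl 2-[(1R)-1-[(3S)-3-methyl-3-(triethylsilyloxy)pent-4-en-1-yl]cyclohex-2-en-1-yl]acetate (C9 as in 20) | C=C[C@@](C)(O[Si](CC)(CC)CC)CC[C@@]1(C=CCCC1)CC(=O)OCC
F2 | step 10 | 2-[1-[(3S)-3-methyl-3-(triethylsilyloxy)pent-4-en-1-yl]cyclohex-2-en-1-yl]acetic acid (C9 as in 20) | C=C[C@@](C)(O[Si](CC)(CC)CC)CC[C@@]1(C=CCCC1)CC(=O)O
F3 | step 10 | (4S)-4-benzyl-3-acyl-oxazolidin-2-one of F2 | C=C[C@@](C)(O[Si](CC)(CC)CC)CC[C@@]1(C=CCCC1)CC(=O)N2[C@@H](Cc3ccccc3)COC2=O
F4 | step 10 | (4S)-4-benzyl-3-[(2S)-2-methylacyl]oxazolidin-2-one (C8 and C9 as in 20) | C=C[C@@](C)(O[Si](CC)(CC)CC)CC[C@@]1(C=CCCC1)[C@H](C)C(=O)N2[C@@H](Cc3ccccc3)COC2=O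
F5 | step 16 | enedione: (2E,6R)-3-methyl-6-[(1S)-1-[(3S)-3-methyl-3-(triethylsilyloxy)pent-4-en-1-yl]-4-oxocyclohex-2-en-1-yl]hept-2-en-4-one | C=C[C@@](C)(O[Si](CC)(CC)CC)CC[C@@]1(C=CC(=O)CC1)[C@H](C)CC(=O)/C(C)=C/C
F6 | step 16 | 2-(pyrrolidin-1-yl) diene analogue of 30 | C=C[C@@](C)(O[Si](CC)(CC)CC)CC[C@@]1(C=CC(N2CCCC2)=CC1)[C@H](C)CC(=O)/C(C)=C/C
F7 | step 16 | tricyclic 2-(pyrrolidin-1-yl)-1-ene 6-ketone (enamine analogue of 31) | C=C[C@@](C)(O[Si](CC)(CC)CC)CC[C@@]12C[C@H]3C(N4CCCC4)=C[C@@H]1[C@](C)([C@@H]3C)C(=O)C[C@H]2C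
F8 | step 16 | tricyclic 2,6-dione, 13-O-triethylsilyl | C=C[C@@](C)(O[Si](CC)(CC)CC)CC[C@@]12C[C@H]3C(=O)C[C@@H]1[C@](C)([C@@H]3C)C(=O)C[C@H]2C
F9 | step 17 | 6-epi alcohol (axial, 6S) of 32 | C=C[C@@](C)(O[Si](CC)(CC)CC)CC[C@@]12C[C@H]3C(O[Si](C)(C)C(C)(C)C)=C[C@@H]1[C@](C)([C@@H]3C)[C@@H](O)C[C@H]2C
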